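Its constants are invented; no experiment stands behind them.

Over the 80 s of this flask the gas had to enter solution while the starting material was being spent on two partners, dissolved gas and target, so I drew the target curve first.

starting material 2.9 M; gas phase 170 mM (held); protic impurity 1.45 M; time 80 s

    gas phase ⇌ dissolved gas, rate k1*(csat - [dissolved gas]) (k1 = 0.699 s⁻¹, csat = 170 mM)
    starting material + dissolved gas → target (k2 = 2.84 L mol⁻¹ s⁻¹)
    starting material ⇌ dormant form (K3 = 1.0, k3 = 0.0241 s⁻¹)
    starting material + target → side product (k4 = 0.0537 L mol⁻¹ s⁻¹)
    dissolved gas + protic impurity → quenched reagent (k5 = 0.00876 L mol⁻¹ s⁻¹)

- a species is counted by the starting material in it: one side product counts as two
- at the start none of the gas is dissolved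
- run time (flask): 80 s

1. target at 80 s, in percent of the starting material charged
2. concentration of dissolved gas in solution at 80 s, in percent of saturation

I counted everything as fractions of the charged starting material. In this flask dissolved gas had a half-life of 0.084 s by the target-forming step at the charge, shorter than the 0.992 s of transfer from the gas phase, so I let each arriving portion of gas be caught at once, and the slope of the target curve began near the gas supply, in fractions of the charge:

  supply = 0.0410 s⁻¹

The side reaction removes one starting material and one target together, so it leaves their gap untouched, and the gap closes at twice the supply. With the dormant form set aside, the two curves cross at:

  crossing = 12.2 s

That is the symmetric point, and I made it the zero of my scale. The balance number is the side-reaction rate with starting material and target each at 0.5 of the charge, divided by the gas supply: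

  balance number = 0.950

This stood close to one, so I drew a knee around the crossing, where the side reaction could nearly match the supply. After it the curve bends towards a level reached as the dormant form returns. My reckoning stopped there: it promised side product of the same order as target, but gave no level.

The forecast gave 50.3 % of target and 96.6 % of saturation, on this ground: "The gas transfer is fast compared with the chemistry". My own reckoning differed on this ground at the start of the run, where I had transfer at 0.992 s slower than capture at 0.084 s.

The simulation gave 50.7 % of target and 96.4 % of saturation, both within the margin of the forecast. Side product in this flask stood at 45.3 % of the charge at 80.0 s. The balance number of this flask was 0.950; the neighbour flask, with 1.7 M of starting material, has a balance number of 0.327, lower than that of this flask, and there target reached 66.7 % and side product 30.2 %.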